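**Retrosynthetic overview**

1. Target 25 ← 24 by one global desilylation. Ring B (pyran: C1, O2, C3, C4, C4a, C8a) is closed last, by Meyer–Schuster rearrangement and cyclodehydration of hydroxy alkynol 22 (O2–C3 bond); C1 is attached to C8a beforehand by Stille hydroxymethylation of vinyl bromide 20.
2. Ring A (carbocycle C4a–C5–C6–C7–C8–C8a) ← the five-membered ring (C8, C7, C6, C5, C4a) of silyl enol ether 18: dibromocarbene inserts C8a between C8 and C4a through a 6,6-dibromobicyclo[3.1.0]hexane whose internal C8–C4a bond opens, giving the 2-bromo-enone with C8a=C4a in place.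
3. Enabling feature: C7 is quaternary (methyl, aroyloxy), so the C8 ketone of cyclopentanone 17 can enolise only towards C4a. The single enol ether C8=C4a, its siloxy donor on C8 and the strained cyclopropane with a geminal bromide on C8a direct cleavage to exactly the C8–C4a bond; C6 and C7 are spectators.
4. 17 ← enolate alkylation at C4a with bromide 15 (C4, C3 and the propenyl carbons as a propargylic silyl ether) ← 9 ← CBS desymmetrisation of achiral dione 7 (sets C6 and C7) ← hypervalent-iodine acyloxylation of dione 5 with acid 4 (hindered C7–O ester bond made at carbon).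
5. Ring order: aromatic ring C (bought, in 1) → five-membered carbocycle (bought, in 5) → ring A by expansion (step 12) → ring B (step 15).

Key step: step 12

**Remarks**

- Atom numbers are those of the 1H-isochromene core of the target (C1, O2, C3, C4, C4a, C5–C8, C8a).
- ArCO = 2-methoxy-6-methyl-4-(triisopropylsilyloxy)benzoyl.
- Assumed commercial: 1, 5, 10 and (tributylstannyl)methanol.
- The carbinol centre of 10 is destroyed in step 15; one enantiomer is used only to keep intermediates single diastereomers.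
- The C4a epimers of 17 are not separated; that centre is destroyed in step 11.

**Route**

Step 1
Reactants: 1 2,4-dihydroxy-6-methylbenzaldehyde
Product: 2 2-hydroxy-6-methyl-4-(triisopropylsilyloxy)benzaldehyde
Conditions: TIPSCl, imidazole, DMF, 0 °C to rt
Reagents that add atoms: chlorotriisopropylsilane CC(C)[Si](Cl)(C(C)C)C(C)C
Why: Selective phenol silylation should occur at the 4-hydroxyl because the 2-hydroxyl is deactivated by its hydrogen bond to the formyl group.

Step 2
Reactants: 2 2-hydroxy-6-methyl-4-(triisopropylsilyloxy)benzaldehyde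
Product: 3 2-methoxy-6-methyl-4-(triisopropylsilyloxy)benzaldehyde
Conditions: MeI, K2CO3, acetone, reflux
Reagents that add atoms: iodomethane CI
Why: Williamson O-methylation of the remaining chelated phenol should proceed under conditions that leave an aryl triisopropylsilyl ether intact.

Step 3
Reactants: 3 2-methoxy-6-methyl-4-(triisopropylsilyloxy)benzaldehyde
Product: 4 ArCO2H (2-methoxy-6-methyl-4-(triisopropylsilyloxy)benzoic acid)
Conditions: NaClO2, NaH2PO4, 2-methyl-2-butene, t-BuOH/H2O, rt
Reagents that add atoms: sodium chlorite [Na+].[O-]Cl=O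
Why: Pinnick oxidation converts the hindered aldehyde into the acid under buffered conditions, the alkene scavenging hypochlorous acid so that the electron-rich ring is not chlorinated.

Step 4
Reactants: 4 ArCO2H (2.1 equiv, one equivalent is returned) and 5 2-methylcyclopentane-1,3-dione
Product: 7 2-methyl-1,3-dioxocyclopentan-2-yl ester of ArCO2H, via bis(aroyloxy)iodobenzene 6 (not isolated)
Conditions: PhI(OAc)2, chlorobenzene, 50 °C, reduced pressure (removal of AcOH); then 5, MeCN, 0 °C to rt
Reagents that add atoms: (diacetoxyiodo)benzene CC(=O)OI(OC(C)=O)c1ccccc1 (its PhI unit is found in 6 only)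
Why: Ligand exchange gives the trivalent-iodine dicarboxylate 6, the enol of 5 binds to iodine and reductive ligand coupling forms the C7–O bond at carbon (hypervalent-iodine α-acyloxylation of a 1,3-dicarbonyl), so the hindered tertiary ester is made without acylating a tertiary alcohol.

Step 5
Reactants: 7 2-methyl-1,3-dioxocyclopentan-2-yl ester of ArCO2H
Product: 8 (1R,2R)-2-hydroxy-1-methyl-5-oxocyclopentyl ester of ArCO2H
Conditions: (S)-2-methyl-CBS-oxazaborolidine (20 mol %), BH3·SMe2 (0.6 equiv), THF, −40 °C; MeOH, then aqueous work-up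
Reagents that add atoms: none
Why: Corey–Bakshi–Shibata desymmetrisation should reduce one of the two enantiotopic ketones; the catalyst (quaternary C7 as the large flank) sets C6 as R, and hydride delivery anti to the bulky, electronegative aroyloxy group (steric and polar Felkin–Anh preference) places the new hydroxyl cis to the ester, which fixes C7 as R.

Step 6
Reactants: 8 (1R,2R)-2-hydroxy-1-methyl-5-oxocyclopentyl ester of ArCO2H
Product: 9 (1R,2R)-2-(tert-butyldimethylsilyloxy)-1-methyl-5-oxocyclopentyl ester of ArCO2H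
Conditions: TBSOTf, 2,6-lutidine, CH2Cl2, −78 to 0 °C
Reagents that add atoms: tert-butyldimethylsilyl triflate CC(C)(C)[Si](C)(C)OS(=O)(=O)C(F)(F)F
Why: Silylation of the hindered secondary alcohol under non-nucleophilic conditions blocks retro-aldol opening and later keeps O6 from competing with O2 in the pyran closure.

Step 7
Reactants: 10 (R)-but-3-yn-2-ol
Product: 11 (R)-triethyl(but-3-yn-2-yloxy)silane
Conditions: TESCl, imidazole, CH2Cl2, 0 °C
Reagents that add atoms: chlorotriethylsilane CC[Si](Cl)(CC)CC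
Why: Standard silyl protection gives an ether that survives bases and can later be removed in the presence of the tert-butyldimethylsilyl and aryl triisopropylsilyl ethers.

Step 8
Reactants: 11 (R)-triethyl(but-3-yn-2-yloxy)silane
Product: 13 (R)-4-(triethylsilyloxy)pent-2-yn-1-ol, via lithium acetylide 12 (not isolated)
Conditions: n-BuLi, THF, −78 °C; (CH2O)n, −78 °C to rt; aqueous work-up
Reagents that add atoms: n-butyllithium [Li]CCCC (lithium in 12 only); formaldehyde (as paraformaldehyde) C=O
Why: Acetylide addition to formaldehyde installs the carbon that becomes C4.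

Step 9
Reactants: 13 (R)-4-(triethylsilyloxy)pent-2-yn-1-ol
Product: 15 (R)-(5-bromopent-3-yn-2-yloxy)triethylsilane, via propargylic mesylate 14 (not isolated)
Conditions: MsCl, Et3N, CH2Cl2, −20 °C; then LiBr, THF, 0 °C to rt
Reagents that add atoms: methanesulfonyl chloride CS(Cl)(=O)=O (atoms in 14 only); lithium bromide [Li+].[Br-]
Why: Sulfonylation and SN2 displacement by bromide give the primary propargylic bromide without acid that would cleave the triethylsilyl ether.

Step 10
Reactants: 9 (1R,2R)-2-(tert-butyldimethylsilyloxy)-1-methyl-5-oxocyclopentyl ester of ArCO2H and 15 (R)-(5-bromopent-3-yn-2-yloxy)triethylsilane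
Product: 17 (1R,2R,4RS)-2-(tert-butyldimethylsilyloxy)-1-methyl-5-oxo-4-[(4R)-4-(triethylsilyloxy)pent-2-yn-1-yl]cyclopentyl ester of ArCO2H, via lithium enolate 16 (not isolated)
Conditions: LiN(SiMe3)2 (1.05 equiv), THF, −78 °C; then 15, DMPU, −78 to −30 °C
Reagents that add atoms: lithium hexamethyldisilazide [Li]N([Si](C)(C)C)[Si](C)(C)C (lithium in 16 only)
Why: Enolate C-alkylation can occur only at C4a because C7 is quaternary, and the amide base is too weak for lateral metalation of the toluate methyl and too hindered, like the enolate, to attack the 2,6-disubstituted aroyl ester.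

Step 11
Reactants: 17 the alkylated cyclopentanone described in step 10
Product: 18 (1R,5R)-5-(tert-butyldimethylsilyloxy)-1-methyl-3-[(4R)-4-(triethylsilyloxy)pent-2-yn-1-yl]-2-(trimethylsilyloxy)cyclopent-2-en-1-yl ester of ArCO2H
Conditions: TMSOTf, Et3N, CH2Cl2, 0 °C
Reagents that add atoms: trimethylsilyl triflate C[Si](C)(C)OS(=O)(=O)C(F)(F)F
Why: Soft enolisation and O-silylation give the only possible enol ether, C8=C4a, and remove the C4a stereocentre.

Step 12
Reactants: 18 the trimethylsilyl enol ether described in step 11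
Product: 20 (1R,6R)-3-bromo-6-(tert-butyldimethylsilyloxy)-1-methyl-2-oxo-4-[(4R)-4-(triethylsilyloxy)pent-2-yn-1-yl]cyclohex-3-en-1-yl ester of ArCO2H, via dibromocyclopropane 19 (not isolated)
Conditions: CHBr3, KOt-Bu, pentane, −30 °C to rt; then toluene, 60 °C
Reagents that add atoms: bromoform BrC(Br)Br
Why: KOt-Bu and CHBr3 give dibromocarbene by α-elimination, which adds in a concerted cheletropic [2+1] sense to the electron-rich C8=C4a enol ether and closes the three-membered ring of 19 (cis fusion is enforced by the five-membered ring; the two bridgehead centres, set by approach anti to the C6 and C7 oxygen groups, are transient). Strain release then drives a thermally allowed disrotatory two-electron electrocyclic opening of the internal C8–C4a bond with loss of the endo bromide (Woodward–Hoffmann–DePuy mode), the siloxy group on C8 stabilising the 2-bromoallyl cation, and loss of the silyl group as Me3SiBr delivers the enone, so ring A grows from five to six atoms by insertion of C8a. The closest known reaction type is the dihalocarbene ring expansion of cyclic silyl enol ethers to 2-halocycloalk-2-enones. No stereocentre is created in the product, and C6 and C7 lie outside the reacting array and cannot be scrambled. The selectivities needed are the site of insertion, secured because quaternary C7 leaves C8=C4a as the only enol ether; cleavage of the internal and not an external cyclopropane bond, secured by the donor on C8 and the geminal bromide on C8a; and chemoselectivity for the enol ether over the alkyne and the arene, secured by the electrophilic carbene.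

Step 13
Reactants: 20 the 2-bromo-enone described in step 12
Product: 21 (1R,6R)-6-(tert-butyldimethylsilyloxy)-3-(hydroxymethyl)-1-methyl-2-oxo-4-[(4R)-4-(triethylsilyloxy)pent-2-yn-1-yl]cyclohex-3-en-1-yl ester of ArCO2H
Conditions: Bu3SnCH2OH, Pd(PPh3)4 (10 mol %), 1,4-dioxane, 90 °C
Reagents that add atoms: (tributylstannyl)methanol OC[Sn](CCCC)(CCCC)CCCC
Why: Stille coupling at the activated α-bromo-enone under zerovalent palladium catalysis transfers the hydroxymethyl group and so attaches C1 with O2 to C8a.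

Step 14
Reactants: 21 the hydroxymethyl enone described in step 13
Product: 22 (1R,6R)-6-(tert-butyldimethylsilyloxy)-3-(hydroxymethyl)-4-[(4R)-4-hydroxypent-2-yn-1-yl]-1-methyl-2-oxocyclohex-3-en-1-yl ester of ArCO2H
Conditions: PPTS (cat.), MeOH, 0 °C to rt
Reagents that add atoms: none
Why: Mild acid methanolysis should remove the unhindered secondary triethylsilyl ether while the hindered tert-butyldimethylsilyl ether and the aryl triisopropylsilyl ether stay.

Step 15
Reactants: 22 the diol described in step 14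
Product: 24 (6R,7R)-6-(tert-butyldimethylsilyloxy)-7-methyl-8-oxo-3-[(E)-prop-1-en-1-yl]-5,6,7,8-tetrahydro-1H-isochromen-7-yl ester of ArCO2H, via hydroxy enone 23 (not isolated)
Conditions: Ph3PAuNTf2 (5 mol %), MeOH (2 equiv), toluene, rt; then PPTS (20 mol %), 4 Å molecular sieves, 40 °C
Reagents that add atoms: none
Why: Meyer–Schuster rearrangement catalysed by monovalent gold moves the oxygen to C3 and gives the (E)-propenyl ketone 23; the C1 hydroxyl then adds to C3 and the hemiketal dehydrates towards the doubly activated C4 methylene, giving the conjugated pyran (a competing 6-exo hydroalkoxylation followed by allylic dehydration would converge on the same product).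

Step 16
Reactants: 24 the bis-silyl ether described in step 15
Product: 25 (6R,7R)-6-hydroxy-7-methyl-8-oxo-3-[(E)-prop-1-en-1-yl]-5,6,7,8-tetrahydro-1H-isochromen-7-yl 4-hydroxy-2-methoxy-6-methylbenzoate (target)
Conditions: Bu4NF, AcOH (1:1), THF, 0 °C to rt
Reagents that add atoms: none
Why: Buffered fluoride desilylation should free the phenol and the C6 alcohol without base-induced vinylogous elimination of O6 or acyl migration of the hindered ester.

**Compound list**

1 | 2,4-dihydroxy-6-methylbenzaldehyde | Cc1cc(O)cc(O)c1C=O | starting material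
2 | 2-hydroxy-6-methyl-4-(triisopropylsilyloxy)benzaldehyde | Cc1cc(O[Si](C(C)C)(C(C)C)C(C)C)cc(O)c1C=O | intermediate
3 | 2-methoxy-6-methyl-4-(triisopropylsilyloxy)benzaldehyde | COc1cc(O[Si](C(C)C)(C(C)C)C(C)C)cc(C)c1C=O | intermediate
4 | 2-methoxy-6-methyl-4-(triisopropylsilyloxy)benzoic acid (ArCO2H) | COc1cc(O[Si](C(C)C)(C(C)C)C(C)C)cc(C)c1C(=O)O | intermediate
5 | 2-methylcyclopentane-1,3-dione | CC1C(=O)CCC1=O | starting material
6 | bis[2-methoxy-6-methyl-4-(triisopropylsilyloxy)benzoyloxy]iodobenzene (not isolated) | COc1cc(O[Si](C(C)C)(C(C)C)C(C)C)cc(C)c1C(=O)OI(OC(=O)c1c(C)cc(O[Si](C(C)C)(C(C)C)C(C)C)cc1OC)c1ccccc1 | intermediate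
7 | 2-methyl-1,3-dioxocyclopentan-2-yl 2-methoxy-6-methyl-4-(triisopropylsilyloxy)benzoate | CC1(OC(=O)c2c(C)cc(O[Si](C(C)C)(C(C)C)C(C)C)cc2OC)C(=O)CCC1=O | intermediate
8 | (1R,2R)-2-hydroxy-1-methyl-5-oxocyclopentyl 2-methoxy-6-methyl-4-(triisopropylsilyloxy)benzoate | O=C1[C@](C)(OC(=O)c2c(C)cc(O[Si](C(C)C)(C(C)C)C(C)C)cc2OC)[C@H](O)CC1 | intermediate
9 | (1R,2R)-2-(tert-butyldimethylsilyloxy)-1-methyl-5-oxocyclopentyl 2-methoxy-6-methyl-4-(triisopropylsilyloxy)benzoate | O=C1[C@](C)(OC(=O)c2c(C)cc(O[Si](C(C)C)(C(C)C)C(C)C)cc2OC)[C@H](O[Si](C)(C)C(C)(C)C)CC1 | intermediate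
10 | (R)-but-3-yn-2-ol | C[C@@H](O)C#C | starting material
11 | (R)-triethyl(but-3-yn-2-yloxy)silane | C[C@@H](O[Si](CC)(CC)CC)C#C | intermediate
12 | lithium acetylide of 11 (not isolated) | C[C@@H](O[Si](CC)(CC)CC)C#C[Li] | intermediate
13 | (R)-4-(triethylsilyloxy)pent-2-yn-1-ol | C[C@@H](O[Si](CC)(CC)CC)C#CCO | intermediate
14 | (R)-4-(triethylsilyloxy)pent-2-yn-1-yl methanesulfonate (not isolated) | C[C@@H](O[Si](CC)(CC)CC)C#CCOS(C)(=O)=O | intermediate
15 | (R)-(5-bromopent-3-yn-2-yloxy)triethylsilane | C[C@@H](O[Si](CC)(CC)CC)C#CCBr | intermediate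
16 | lithium enolate of 9, C8(OLi)=C4a (not isolated) | [Li]OC1=CC[C@@H](O[Si](C)(C)C(C)(C)C)[C@@]1(C)OC(=O)c2c(C)cc(O[Si](C(C)C)(C(C)C)C(C)C)cc2OC | intermediate
17 | (1R,2R,4RS)-2-(tert-butyldimethylsilyloxy)-1-methyl-5-oxo-4-[(4R)-4-(triethylsilyloxy)pent-2-yn-1-yl]cyclopentyl 2-methoxy-6-methyl-4-(triisopropylsilyloxy)benzoate (epimers at the alkylated carbon) | O=C1[C@](C)(OC(=O)c2c(C)cc(O[Si](C(C)C)(C(C)C)C(C)C)cc2OC)[C@H](O[Si](C)(C)C(C)(C)C)CC1CC#C[C@@H](C)O[Si](CC)(CC)CC | intermediate
18 | (1R,5R)-5-(tert-butyldimethylsilyloxy)-1-methyl-3-[(4R)-4-(triethylsilyloxy)pent-2-yn-1-yl]-2-(trimethylsilyloxy)cyclopent-2-en-1-yl 2-methoxy-6-methyl-4-(triisopropylsilyloxy)benzoate | C[Si](C)(C)OC1=C(CC#C[C@@H](C)O[Si](CC)(CC)CC)C[C@@H](O[Si](C)(C)C(C)(C)C)[C@@]1(C)OC(=O)c2c(C)cc(O[Si](C(C)C)(C(C)C)C(C)C)cc2OC | intermediate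
19 | 6,6-dibromo-1-(trimethylsilyloxy)bicyclo[3.1.0]hexane adduct of 18, cyclopropane cis-fused on the face anti to the C6 and C7 oxygen groups (not isolated) | C[Si](C)(C)O[C@@]12C(Br)(Br)[C@]1(CC#C[C@@H](C)O[Si](CC)(CC)CC)C[C@@H](O[Si](C)(C)C(C)(C)C)[C@@]2(C)OC(=O)c3c(C)cc(O[Si](C(C)C)(C(C)C)C(C)C)cc3OC | intermediate
20 | (1R,6R)-3-bromo-6-(tert-butyldimethylsilyloxy)-1-methyl-2-oxo-4-[(4R)-4-(triethylsilyloxy)pent-2-yn-1-yl]cyclohex-3-en-1-yl 2-methoxy-6-methyl-4-(triisopropylsilyloxy)benzoate | O=C1C(Br)=C(CC#C[C@@H](C)O[Si](CC)(CC)CC)C[C@@H](O[Si](C)(C)C(C)(C)C)[C@@]1(C)OC(=O)c2c(C)cc(O[Si](C(C)C)(C(C)C)C(C)C)cc2OC | intermediate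
21 | (1R,6R)-6-(tert-butyldimethylsilyloxy)-3-(hydroxymethyl)-1-methyl-2-oxo-4-[(4R)-4-(triethylsilyloxy)pent-2-yn-1-yl]cyclohex-3-en-1-yl 2-methoxy-6-methyl-4-(triisopropylsilyloxy)benzoate | O=C1C(CO)=C(CC#C[C@@H](C)O[Si](CC)(CC)CC)C[C@@H](O[Si](C)(C)C(C)(C)C)[C@@]1(C)OC(=O)c2c(C)cc(O[Si](C(C)C)(C(C)C)C(C)C)cc2OC | intermediate
22 | (1R,6R)-6-(tert-butyldimethylsilyloxy)-3-(hydroxymethyl)-4-[(4R)-4-hydroxypent-2-yn-1-yl]-1-methyl-2-oxocyclohex-3-en-1-yl 2-methoxy-6-methyl-4-(triisopropylsilyloxy)benzoate | O=C1C(CO)=C(CC#C[C@@H](C)O)C[C@@H](O[Si](C)(C)C(C)(C)C)[C@@]1(C)OC(=O)c2c(C)cc(O[Si](C(C)C)(C(C)C)C(C)C)cc2OC | intermediate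
23 | (1R,6R)-6-(tert-butyldimethylsilyloxy)-3-(hydroxymethyl)-1-methyl-2-oxo-4-[(E)-2-oxopent-3-en-1-yl]cyclohex-3-en-1-yl 2-methoxy-6-methyl-4-(triisopropylsilyloxy)benzoate (not isolated) | O=C1C(CO)=C(CC(=O)/C=C/C)C[C@@H](O[Si](C)(C)C(C)(C)C)[C@@]1(C)OC(=O)c2c(C)cc(O[Si](C(C)C)(C(C)C)C(C)C)cc2OC | intermediate
24 | (6R,7R)-6-(tert-butyldimethylsilyloxy)-7-methyl-8-oxo-3-[(E)-prop-1-en-1-yl]-5,6,7,8-tetrahydro-1H-isochromen-7-yl 2-methoxy-6-methyl-4-(triisopropylsilyloxy)benzoate | C/C=C/C1=CC2=C(CO1)C(=O)[C@](C)(OC(=O)c3c(C)cc(O[Si](C(C)C)(C(C)C)C(C)C)cc3OC)[C@H](O[Si](C)(C)C(C)(C)C)C2 | intermediate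
25 | (6R,7R)-6-hydroxy-7-methyl-8-oxo-3-[(E)-prop-1-en-1-yl]-5,6,7,8-tetrahydro-1H-isochromen-7-yl 4-hydroxy-2-methoxy-6-methylbenzoate | C/C=C/C1=CC2=C(CO1)C(=O)[C@](C)(OC(=O)c1c(C)cc(O)cc1OC)[C@H](O)C2 | target

**Step count**

Total: 16 steps. Longest linear sequence: 13 steps (steps 1–6 and 10–16, from 1).

**Steps most likely to fail, with fallbacks**

Step 15. The free C1 hydroxyl may attack the gold-activated alkyne in the 7-endo sense, or the propargylic system may ionise, giving regioisomeric enol ethers and loss of alkene geometry. The fallback sets out from 20 and runs the gold step before any internal nucleophile is present. Methanolysis (PPTS, MeOH) of the triethylsilyl ether of 20 should give the bromo-enone propargylic alcohol F5. Its Meyer–Schuster rearrangement (Ph3PAuNTf2, MeOH, toluene) should give the bromo-enone (E)-propenyl ketone F6. Stille hydroxymethylation of F6 (Bu3SnCH2OH, Pd(PPh3)4) then comes back to the route at 23, which closes to 24 with PPTS and molecular sieves as in step 15.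

Step 4. The ligand coupling may fail to transfer the hindered aroate from iodine to the tertiary carbon, so that acetate is captured or the dione is merely oxidised. The fallback sets out from 5. Enol hydroxylation with dimethyldioxirane in acetone should give 2-hydroxy-2-methylcyclopentane-1,3-dione F1. Acid 4 is converted with 1-chloro-N,N,2-trimethylprop-1-en-1-amine into 2-methoxy-6-methyl-4-(triisopropylsilyloxy)benzoyl chloride F2. Acylation of F1 with F2 (Et3N, DMAP, CH2Cl2, reflux), which for a 2,6-disubstituted aroyl chloride passes through an acylium-like species, comes back to the route at 7.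

Step 13. Transmetalation of the sp3 stannane at the hindered, tetrasubstituted bromo-enone may be slow, so that protodebromination or decomposition takes over. The fallback sets out from 20. Stille coupling with tributyl(vinyl)stannane (Pd(PPh3)4, dioxane), a fast sp2 transfer, should give the 3-vinyl dienone F3. Lemieux–Johnson cleavage of the terminal vinyl group (OsO4 cat., NaIO4, 2,6-lutidine, dioxane/H2O) should give the 3-formyl enone F4. Selective aldehyde reduction of F4 with NaBH(OAc)3 comes back to the route at 21.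

**Further compounds**

F1 | step 4 | 2-hydroxy-2-methylcyclopentane-1,3-dione | CC1(O)C(=O)CCC1=O
F2 | step 4 | 2-methoxy-6-methyl-4-(triisopropylsilyloxy)benzoyl chloride | COc1cc(O[Si](C(C)C)(C(C)C)C(C)C)cc(C)c1C(Cl)=O
F3 | step 13 | (1R,6R)-6-(tert-butyldimethylsilyloxy)-1-methyl-2-oxo-4-[(4R)-4-(triethylsilyloxy)pent-2-yn-1-yl]-3-vinylcyclohex-3-en-1-yl 2-methoxy-6-methyl-4-(triisopropylsilyloxy)benzoate | O=C1C(C=C)=C(CC#C[C@@H](C)O[Si](CC)(CC)CC)C[C@@H](O[Si](C)(C)C(C)(C)C)[C@@]1(C)OC(=O)c2c(C)cc(O[Si](C(C)C)(C(C)C)C(C)C)cc2OC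
F4 | step 13 | (1R,6R)-6-(tert-butyldimethylsilyloxy)-3-formyl-1-methyl-2-oxo-4-[(4R)-4-(triethylsilyloxy)pent-2-yn-1-yl]cyclohex-3-en-1-yl 2-methoxy-6-methyl-4-(triisopropylsilyloxy)benzoate | O=C1C(C=O)=C(CC#C[C@@H](C)O[Si](CC)(CC)CC)C[C@@H](O[Si](C)(C)C(C)(C)C)[C@@]1(C)OC(=O)c2c(C)cc(O[Si](C(C)C)(C(C)C)C(C)C)cc2OC
F5 | step 15 | (1R,6R)-3-bromo-6-(tert-butyldimethylsilyloxy)-4-[(4R)-4-hydroxypent-2-yn-1-yl]-1-methyl-2-oxocyclohex-3-en-1-yl 2-methoxy-6-methyl-4-(triisopropylsilyloxy)benzoate | O=C1C(Br)=C(CC#C[C@@H](C)O)C[C@@H](O[Si](C)(C)C(C)(C)C)[C@@]1(C)OC(=O)c2c(C)cc(O[Si](C(C)C)(C(C)C)C(C)C)cc2OC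
F6 | step 15 | (1R,6R)-3-bromo-6-(tert-butyldimethylsilyloxy)-1-methyl-2-oxo-4-[(E)-2-oxopent-3-en-1-yl]cyclohex-3-en-1-yl 2-methoxy-6-methyl-4-(triisopropylsilyloxy)benzoate | O=C1C(Br)=C(CC(=O)/C=C/C)C[C@@H](O[Si](C)(C)C(C)(C)C)[C@@]1(C)OC(=O)c2c(C)cc(O[Si](C(C)C)(C(C)C)C(C)C)cc2OC
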